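## Retrosynthetic overview
1. Last bond changes: a lipase (serine hydrolase class) removes the 4'''-acetate by alcoholysis at neutral pH, after hydrogenolysis of the two peri benzyl ethers. No base touches the finished flavanone.
2. C2–C1' disconnection: an enantioselective rhodium-catalysed Hayashi–Miyaura 1,4-addition of a biaryl-flavone boronic acid to 5-benzyloxy-7-methoxychromone joins the halves and sets C2 as S.
3. The boronic acid comes from an aryl chloride by Miyaura borylation. Its flavone pyranone ring comes from a chalcone (Claisen–Schmidt condensation, then I2/DMSO).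
4. The 3'–8'' biaryl bond is made by Suzuki coupling at the acetophenone stage (3-iodoacetophenone plus 5-chloro-2-methoxyphenylboronic acid).
5. Both halves start from 2',6'-dihydroxy-4'-methoxyacetophenone. Ring order: chromone pyranone of the future flavanone half, then the biaryl bond, then the flavone pyranone, then saturation of the chromone ring on fragment union.

Assumption: the SMILES gives no descriptor for the 3'–8'' biaryl axis, so it is treated as equilibrating and C2 is the only stereo-element controlled.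

## Route

Step 1
Reactants: 1 1-(2,6-dihydroxy-4-methoxyphenyl)ethanone
Product: 2 1-[2-(benzyloxy)-6-hydroxy-4-methoxyphenyl]ethanone
Conditions: BnBr (1.05 equiv), K2CO3 (1.2 equiv), acetone, reflux, 8 h
Reagents that add atoms: benzyl bromide, BrCc1ccccc1
Why: Williamson etherification of a mirror-symmetric diol can give only one mono-ether, and the remaining OH is hydrogen-bonded to the ketone, which slows a second alkylation.

Step 2
Reactants: 2 1-[2-(benzyloxy)-6-hydroxy-4-methoxyphenyl]ethanone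
Product: 4 5-(benzyloxy)-7-methoxy-4H-chromen-4-one, via enaminone 3 (not isolated)
Conditions: DMF-DMA (3 equiv), toluene, 100 °C, 3 h; solvent swap; conc. HCl (2 equiv), CH2Cl2, rt, 1 h
Reagents that add atoms: N,N-dimethylformamide dimethyl acetal, COC(OC)N(C)C
Why: The methyl ketone condenses with the amide acetal, and acid then drives phenol addition and loss of dimethylamine (enaminone chromone synthesis), conditions mild enough to spare the benzyl ether.

Step 3
Reactants: 2 1-[2-(benzyloxy)-6-hydroxy-4-methoxyphenyl]ethanone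
Product: 5 1-[6-(benzyloxy)-2-hydroxy-3-iodo-4-methoxyphenyl]ethanone
Conditions: NIS (1.02 equiv), DMF, 0 °C to rt, dark, 4 h
Reagents that add atoms: N-iodosuccinimide, O=C1CCC(=O)N1I
Why: Electrophilic aromatic iodination takes the site ortho to the chelated free OH (flanked by OH/OMe, less crowded than the OMe/OBn site), the same preference that sends iodine to C6 of 5-hydroxy-7-alkoxyflavones, and an HMBC cross-peak from the chelated OH to the C–I carbon confirms it.

Step 4
Reactants: 5 1-[6-(benzyloxy)-2-hydroxy-3-iodo-4-methoxyphenyl]ethanone; 6 (5-chloro-2-methoxyphenyl)boronic acid (1.4 equiv)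
Product: 7 1-[6-(benzyloxy)-3-(5-chloro-2-methoxyphenyl)-2-hydroxy-4-methoxyphenyl]ethanone
Conditions: Pd(PPh3)4 (5 mol%), K2CO3 (3 equiv), 1,4-dioxane/H2O 4:1, 90 °C, 12 h, argon
Reagents that add atoms: none
Why: In this Suzuki–Miyaura coupling the PPh3-ligated zerovalent palladium inserts only into the C–I bond, so the electron-rich C–Cl bond survives as the later boron handle.

Step 5
Reactants: 7 1-[6-(benzyloxy)-3-(5-chloro-2-methoxyphenyl)-2-hydroxy-4-methoxyphenyl]ethanone; 8 4-(methoxymethoxy)benzaldehyde (1.2 equiv)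
Product: 9 (E)-1-[6-(benzyloxy)-3-(5-chloro-2-methoxyphenyl)-2-hydroxy-4-methoxyphenyl]-3-[4-(methoxymethoxy)phenyl]prop-2-en-1-one
Conditions: KOH (50% aq, 10 equiv), EtOH, rt, 36 h; cold 1 M HCl to pH 4
Reagents that add atoms: none
Why: Claisen–Schmidt condensation with a non-enolisable, fully etherified aldehyde gives the E-chalcone, and the benzyl, MOM and aryl chloride groups are all inert to hydroxide.

Step 6
Reactants: 9 (E)-chalcone
Product: 11 5-(benzyloxy)-8-(5-chloro-2-methoxyphenyl)-2-(4-hydroxyphenyl)-7-methoxy-4H-chromen-4-one, via MOM flavone 10 (not isolated)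
Conditions: I2 (10 mol%), DMSO, 120 °C, 3 h; cool to 50 °C, MeOH, conc. HCl (to about 2 M), 50 °C, 2 h; aq. Na2S2O3 work-up
Reagents that add atoms: none
Why: Iodine-catalysed oxidative cyclisation (oxa-Michael addition, alpha-iodination, loss of HI, DMSO as terminal oxidant) closes the flavone through the only free OH so the aryl group ends at C8, and the acid stage completes any partial MOM acetal hydrolysis so one product results.

Step 7
Reactants: 11 4'-hydroxyflavone
Product: 12 4-[5-(benzyloxy)-8-(5-chloro-2-methoxyphenyl)-7-methoxy-4-oxo-4H-chromen-2-yl]phenyl acetate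
Conditions: Ac2O (1.5 equiv), pyridine (3 equiv), DMAP (5 mol%), CH2Cl2, rt, 2 h
Reagents that add atoms: acetic anhydride, CC(=O)OC(C)=O
Why: O-Acylation of the only free phenol gives an ester that keeps the boron intermediates soluble and non-acidic, withstands KOAc, periodate and H2, and sits at an unhindered para position that lipases accept.

Step 8
Reactants: 12 aryl chloride acetate
Product: 13 4-{5-(benzyloxy)-7-methoxy-8-[2-methoxy-5-(4,4,5,5-tetramethyl-1,3,2-dioxaborolan-2-yl)phenyl]-4-oxo-4H-chromen-2-yl}phenyl acetate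
Conditions: B2pin2 (1.5 equiv), Pd2(dba)3 (2 mol%), XPhos (8 mol%), KOAc (3 equiv), 1,4-dioxane, 105 °C, 8 h
Reagents that add atoms: bis(pinacolato)diboron, CC1(C)OB(OC1(C)C)B1OC(C)(C)C(C)(C)O1
Why: Miyaura borylation with a bulky electron-rich biaryl phosphine activates even a para-methoxy aryl chloride, and anhydrous KOAc harms neither the aryl acetate nor the flavone.

Step 9
Reactants: 13 pinacol boronate
Product: 14 {3-[2-(4-acetoxyphenyl)-5-(benzyloxy)-7-methoxy-4-oxo-4H-chromen-8-yl]-4-methoxyphenyl}boronic acid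
Conditions: NaIO4 (3 equiv), THF/H2O 4:1, rt, 30 min; 1 M HCl (1 equiv), rt, 6 h
Reagents that add atoms: water, O
Why: Oxidative glycol cleavage of the released pinacol pulls the boronate hydrolysis to completion under mildly acidic conditions that leave the aryl acetate intact, giving the free boronic acid that transmetalates fastest to rhodium.

Step 10
Reactants: 14 biaryl-flavone boronic acid (1.0 equiv); 4 5-(benzyloxy)-7-methoxy-4H-chromen-4-one (1.5 equiv)
Product: 15 4-{5-(benzyloxy)-8-[5-((2S)-5-(benzyloxy)-7-methoxy-4-oxochroman-2-yl)-2-methoxyphenyl]-7-methoxy-4-oxo-4H-chromen-2-yl}phenyl acetate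
Conditions: [RhCl(C2H4)2]2 (1.5 mol%), (S)-MeO-F12-BIPHEP [(S)-6,6'-dimethoxybiphenyl-2,2'-diylbis(bis(3,4,5-trifluorophenyl)phosphine)] (3.3 mol%), KOH (10 mol%, aq), CH2Cl2/H2O 10:1, 25 °C, 4–6 h
Reagents that add atoms: none
Why: In this Hayashi–Miyaura asymmetric 1,4-addition the aryl group on monovalent rhodium inserts into the chromone C2=C3 bond from the face left open by the (S)-biaryl diphosphine (the sense by which (S)-BINAP-type ligands give (S)-3-arylcyclohexanones, here 2S, checked by chiral HPLC and CD), and the two benzylated peri oxygens prevent acac-like chelation of rhodium while the room-temperature, nearly neutral medium avoids retro-oxa-Michael racemisation.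

Step 11
Reactants: 15 (2S)-dibenzyl ether acetate
Product: 16 4-{5-hydroxy-8-[5-((2S)-5-hydroxy-7-methoxy-4-oxochroman-2-yl)-2-methoxyphenyl]-7-methoxy-4-oxo-4H-chromen-2-yl}phenyl acetate
Conditions: H2 (1 atm), Pd/C (10 wt% Pd, 10 mol%), EtOAc/THF 1:1, rt, 2–3 h, stopped at full conversion
Reagents that add atoms: none
Why: Neutral catalytic hydrogenolysis cleaves the two aryl benzyl ethers well before the flavone C=C, the chelated ketones or the ring C2–O bond react, and it does not affect C2 or the acetate.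

Step 12
Reactants: 16 (2S)-4'''-acetate
Product: 17 (2S)-2,3-dihydroamentoflavone 7,4',7''-tri-O-methyl ether (target)
Conditions: immobilised Burkholderia cepacia lipase, 1-butanol (10 equiv), THF, 40 °C, 24–36 h; filter off the enzyme
Reagents that add atoms: none
Why: A lipase (serine hydrolase, EC 3.1.1.3) passes the exposed para-aryl acetate through its acyl-enzyme to 1-butanol (enzymatic transesterification) at neutral pH, so the ester goes without the base that would open the 5-hydroxyflavanone by retro-oxa-Michael reaction and racemise C2.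

## Compound list
1 | 1-(2,6-dihydroxy-4-methoxyphenyl)ethanone | CC(=O)c1c(O)cc(OC)cc1O | starting material
2 | 1-[2-(benzyloxy)-6-hydroxy-4-methoxyphenyl]ethanone | CC(=O)c1c(O)cc(OC)cc1OCc1ccccc1 | intermediate
3 | (E)-1-[2-(benzyloxy)-6-hydroxy-4-methoxyphenyl]-3-(dimethylamino)prop-2-en-1-one | CN(C)/C=C/C(=O)c1c(O)cc(OC)cc1OCc1ccccc1 | intermediate
4 | 5-(benzyloxy)-7-methoxy-4H-chromen-4-one | COc1cc(OCc2ccccc2)c2c(=O)ccoc2c1 | intermediate
5 | 1-[6-(benzyloxy)-2-hydroxy-3-iodo-4-methoxyphenyl]ethanone | CC(=O)c1c(O)c(I)c(OC)cc1OCc1ccccc1 | intermediate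
6 | (5-chloro-2-methoxyphenyl)boronic acid | COc1ccc(Cl)cc1B(O)O | starting material
7 | 1-[6-(benzyloxy)-3-(5-chloro-2-methoxyphenyl)-2-hydroxy-4-methoxyphenyl]ethanone | CC(=O)c1c(O)c(-c2cc(Cl)ccc2OC)c(OC)cc1OCc1ccccc1 | intermediate
8 | 4-(methoxymethoxy)benzaldehyde | COCOc1ccc(C=O)cc1 | starting material
9 | (E)-1-[6-(benzyloxy)-3-(5-chloro-2-methoxyphenyl)-2-hydroxy-4-methoxyphenyl]-3-[4-(methoxymethoxy)phenyl]prop-2-en-1-one | COCOc1ccc(/C=C/C(=O)c2c(O)c(-c3cc(Cl)ccc3OC)c(OC)cc2OCc2ccccc2)cc1 | intermediate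
10 | 5-(benzyloxy)-8-(5-chloro-2-methoxyphenyl)-7-methoxy-2-[4-(methoxymethoxy)phenyl]-4H-chromen-4-one | COCOc1ccc(cc1)-c1cc(=O)c2c(OCc3ccccc3)cc(OC)c(-c3cc(Cl)ccc3OC)c2o1 | intermediate
11 | 5-(benzyloxy)-8-(5-chloro-2-methoxyphenyl)-2-(4-hydroxyphenyl)-7-methoxy-4H-chromen-4-one | Oc1ccc(cc1)-c1cc(=O)c2c(OCc3ccccc3)cc(OC)c(-c3cc(Cl)ccc3OC)c2o1 | intermediate
12 | 4-[5-(benzyloxy)-8-(5-chloro-2-methoxyphenyl)-7-methoxy-4-oxo-4H-chromen-2-yl]phenyl acetate | CC(=O)Oc1ccc(cc1)-c1cc(=O)c2c(OCc3ccccc3)cc(OC)c(-c3cc(Cl)ccc3OC)c2o1 | intermediate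
13 | 4-{5-(benzyloxy)-7-methoxy-8-[2-methoxy-5-(4,4,5,5-tetramethyl-1,3,2-dioxaborolan-2-yl)phenyl]-4-oxo-4H-chromen-2-yl}phenyl acetate | CC(=O)Oc1ccc(cc1)-c1cc(=O)c2c(OCc3ccccc3)cc(OC)c(-c3cc(B4OC(C)(C)C(C)(C)O4)ccc3OC)c2o1 | intermediate
14 | {3-[2-(4-acetoxyphenyl)-5-(benzyloxy)-7-methoxy-4-oxo-4H-chromen-8-yl]-4-methoxyphenyl}boronic acid | CC(=O)Oc1ccc(cc1)-c1cc(=O)c2c(OCc3ccccc3)cc(OC)c(-c3cc(B(O)O)ccc3OC)c2o1 | intermediate
15 | 4-{5-(benzyloxy)-8-[5-((2S)-5-(benzyloxy)-7-methoxy-4-oxochroman-2-yl)-2-methoxyphenyl]-7-methoxy-4-oxo-4H-chromen-2-yl}phenyl acetate | COc1cc(OCc2ccccc2)c2c(c1)O[C@H](c1ccc(OC)c(-c3c(OC)cc(OCc4ccccc4)c4c(=O)cc(-c5ccc(OC(C)=O)cc5)oc34)c1)CC2=O | intermediate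
16 | 4-{5-hydroxy-8-[5-((2S)-5-hydroxy-7-methoxy-4-oxochroman-2-yl)-2-methoxyphenyl]-7-methoxy-4-oxo-4H-chromen-2-yl}phenyl acetate | COc1cc(O)c2c(c1)O[C@H](c1ccc(OC)c(-c3c(OC)cc(O)c4c(=O)cc(-c5ccc(OC(C)=O)cc5)oc34)c1)CC2=O | intermediate
17 | (2S)-2,3-dihydroamentoflavone 7,4',7''-tri-O-methyl ether | COc1cc(O)c2c(c1)O[C@H](c1ccc(OC)c(-c3c(OC)cc(O)c4c(=O)cc(-c5ccc(O)cc5)oc34)c1)CC2=O | target

## Step count and risks
Total step count: 12. Longest linear sequence: 11 (steps 1 and 3 to 12); step 2 is the side branch.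

**Step 3 (site of iodination).** If iodine enters between OMe and OBn, the aryl group would end at C6 of the flavone.
- The fallback sets out from 1 and comes back at 5.
- The still symmetric diol 1 is iodinated first (NIS, DMF). Both free ring positions are equivalent there, so only 1-(2,6-dihydroxy-3-iodo-4-methoxyphenyl)ethanone F1 can form.
- Benzylation with BnBr (1.0 equiv) and K2CO3 in acetone then goes to the OH that is not shielded by iodine, which gives 5.

**Step 4 (tri-ortho-substituted biaryl next to a free phenoxide).** The fallback moves both halogenation and coupling to the flavone stage. It sets out from 2 and comes back at 12.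
- Claisen–Schmidt condensation of 2 with 8 gives the chalcone F2.
- I2/DMSO followed by HCl/MeOH leads through the MOM flavone F3 to the 4'-hydroxyflavone F4.
- Ac2O/pyridine gives the flavone acetate F5.
- NIS with catalytic CF3CO2H in MeCN iodinates the now fully O-alkylated ring A at C8 to give the 8-iodoflavone F6.
- A water-free, fluoride-promoted Suzuki coupling of F6 with 6 (Pd(PPh3)4, CsF, DME, 85 °C) keeps the acetate and delivers 12.

**Step 10 (slow insertion into the electron-rich, peri-substituted chromone, or protodeboronation of 14).** The fallback replaces intermolecular aryl transfer by an organocatalytic asymmetric ring closure. It sets out from 2 and comes back at 15.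
- The 8-iodoflavone F6, made from 2 as above, is coupled with commercial (5-formyl-2-methoxyphenyl)boronic acid under the same CsF conditions to give the biaryl aldehyde F7.
- The dianion of 2 (LiN(SiMe3)2, THF, −78 °C) is C-acylated with Boc2O to give the tert-butyl beta-keto ester F8.
- Knoevenagel condensation of F7 with F8 (catalytic piperidine/AcOH, toluene, 4 Å sieves) gives the alkylidene beta-keto ester F9.
- A cinchona-derived bifunctional thiourea (10 mol%, toluene, −25 °C) catalyses the intramolecular oxa-Michael addition to the (2S)-flavanone-3-carboxylate F10. The quinine- or quinidine-based pseudo-enantiomer is chosen by CD so that C2 is S.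
- TsOH in toluene at 80 °C removes the ester group and gives 15, which continues through steps 11 and 12 unchanged.

Further compounds
F1 | step 3 | 1-(2,6-dihydroxy-3-iodo-4-methoxyphenyl)ethanone | CC(=O)c1c(O)cc(OC)c(I)c1O
F2 | step 4 | (E)-1-[2-(benzyloxy)-6-hydroxy-4-methoxyphenyl]-3-[4-(methoxymethoxy)phenyl]prop-2-en-1-one | COCOc1ccc(/C=C/C(=O)c2c(O)cc(OC)cc2OCc2ccccc2)cc1
F3 | step 4 | 5-(benzyloxy)-7-methoxy-2-[4-(methoxymethoxy)phenyl]-4H-chromen-4-one | COCOc1ccc(cc1)-c1cc(=O)c2c(OCc3ccccc3)cc(OC)cc2o1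
F4 | step 4 | 5-(benzyloxy)-2-(4-hydroxyphenyl)-7-methoxy-4H-chromen-4-one | COc1cc(OCc2ccccc2)c2c(=O)cc(-c3ccc(O)cc3)oc2c1
F5 | step 4 | 4-[5-(benzyloxy)-7-methoxy-4-oxo-4H-chromen-2-yl]phenyl acetate | COc1cc(OCc2ccccc2)c2c(=O)cc(-c3ccc(OC(C)=O)cc3)oc2c1
F6 | step 4 | 4-[5-(benzyloxy)-8-iodo-7-methoxy-4-oxo-4H-chromen-2-yl]phenyl acetate | COc1cc(OCc2ccccc2)c2c(=O)cc(-c3ccc(OC(C)=O)cc3)oc2c1I
F7 | step 10 | 4-[5-(benzyloxy)-8-(5-formyl-2-methoxyphenyl)-7-methoxy-4-oxo-4H-chromen-2-yl]phenyl acetate | CC(=O)Oc1ccc(cc1)-c1cc(=O)c2c(OCc3ccccc3)cc(OC)c(-c3cc(C=O)ccc3OC)c2o1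
F8 | step 10 | tert-butyl 3-[2-(benzyloxy)-6-hydroxy-4-methoxyphenyl]-3-oxopropanoate | CC(C)(C)OC(=O)CC(=O)c1c(O)cc(OC)cc1OCc1ccccc1
F9 | step 10 | tert-butyl 2-[2-(benzyloxy)-6-hydroxy-4-methoxybenzoyl]-3-{3-[2-(4-acetoxyphenyl)-5-(benzyloxy)-7-methoxy-4-oxo-4H-chromen-8-yl]-4-methoxyphenyl}prop-2-enoate (E/Z mixture) | CC(C)(C)OC(=O)C(=Cc1ccc(OC)c(c1)-c1c(OC)cc(OCc2ccccc2)c2c(=O)cc(oc12)-c1ccc(OC(C)=O)cc1)C(=O)c1c(O)cc(OC)cc1OCc1ccccc1
F10 | step 10 | tert-butyl (2S)-2-{3-[2-(4-acetoxyphenyl)-5-(benzyloxy)-7-methoxy-4-oxo-4H-chromen-8-yl]-4-methoxyphenyl}-5-(benzyloxy)-7-methoxy-4-oxochromane-3-carboxylate (C3 epimerisable) | CC(C)(C)OC(=O)C1C(=O)c2c(OCc3ccccc3)cc(OC)cc2O[C@@H]1c1ccc(OC)c(c1)-c1c(OC)cc(OCc2ccccc2)c2c(=O)cc(oc12)-c1ccc(OC(C)=O)cc1
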